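**Retrosynthetic overview**
1. Feature: ring A (4-hydroxy-3-methoxyphenyl, on C7') and ring B (3,4-dimethoxyphenyl, on C7) are joined by the chain C7–C8(C9)–C8'(C9')–C7'. Once the termini are made alike, the methyl-bearing methines C8 (S) and C8' (R) are the two homotopic halves of a C2-symmetric (2S,3S)-2,3-dimethylbutane-1,4-diyl unit.
2. Late disconnections: the O-acetyl group; C7–C1 of ring B (Felkin–Anh aryl Grignard addition to the C7 aldehyde, sets 7R); C7'–C1' of ring A (copper-catalysed aryl Grignard/tosylate coupling). These lead back to (2S,3S)-2,3-dimethylbutane-1,4-diol, which is differentiated by monosilylation.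
3. Core disconnection: the bonds C8–C9 and C8'–C9' are both made in one pot on a (5S)-5-menthyloxybutenolide by cuprate 1,4-addition followed by enolate methylation. LiAlH4 then erases the acetal carbon that steers both events.
4. Rings: no ring of the target is built, since rings A and B are bought as aryl bromides. The temporary butenolide ring comes from the furan ring of furfural and is opened directly after the key step.

Key step: step 3

Remark on the chemistry: lignan numbering is used. The target SMILES is read as (7R,8S,8'R), which is (1R,2S,3R) in the butyl acetate name, with 7,8-syn and 8,8'-syn relationships in the zigzag drawing.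

**Step 1**
Reactants: 1 furfural
Product: 3 5-hydroxyfuran-2(5H)-one (racemic), via furfural endoperoxide 2 (not isolated)
Conditions: O2, methylene blue (cat.), hν (visible), MeOH, 20 °C
Reagents that add atoms: dioxygen, O=O
Why: Dye-sensitised photooxygenation, in which singlet oxygen adds to the furan diene in a [4+2] cycloaddition and methanol attacks the formyl group of 2, which fragments with O–O cleavage to the γ-hydroxybutenolide; the hemiacetal carbon forms racemic and is labile, which does not matter here.

**Step 2**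
Reactants: 3 5-hydroxyfuran-2(5H)-one; 4 (1S,2R,5S)-(+)-menthol
Product: 6 (5S)-5-[(1S,2R,5S)-menthyloxy]furan-2(5H)-one, via 5R-epimeric acetal 5 (not isolated)
Conditions: CSA (cat.), toluene, reflux, Dean–Stark; crystallisation from petroleum ether; mother liquor re-equilibrated (CSA) and crystallised again
Reagents that add atoms: none
Why: Acid-catalysed acetalisation of the pseudo-acid gives both C5 epimers, and because these interconvert under acid while only the (5S) acetal of (+)-menthol crystallises, crystallisation with recycling (crystallisation-driven epimerisation) should funnel the material into 6 and fix C5.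

**Step 3**
Reactants: 6 (5S)-5-[(1S,2R,5S)-menthyloxy]furan-2(5H)-one
Product: 8 (3S,4S,5S)-3,4-dimethyl-5-[(1S,2R,5S)-menthyloxy]dihydrofuran-2(3H)-one (3,4-trans and 4,5-trans), via lithium enolate 7 (not isolated)
Conditions: Me2CuLi (from CuI + 2 MeLi), Et2O, −78 °C; then MeI (excess), THF/DMPU, −78 → −20 °C; aq NH4Cl
Reagents that add atoms: lithium dimethylcuprate, [Li+].C[Cu-]C; iodomethane, CI
Why: The Gilman reagent binds the electron-poor C3=C4 bond of 6 as a π-complex, oxidative addition places trivalent copper on C4 and reductive elimination forges the C4–CH3 bond, leaving lithium enolate 7, which attacks MeI at C3 in an SN2 step once DMPU has loosened its aggregates. The closest known reaction type is the tandem (three-component) cuprate conjugate addition/enolate alkylation of butenolides, which is established on 5-alkoxyfuran-2(5H)-ones with anti selectivity in both events. No ring is closed or opened, and the five-membered lactone serves only as a flat, rigid template. C4 is controlled by the acetal carbon C5, whose pseudo-axial menthyloxy group blocks one face so that methyl arrives anti to it (4S); C3 is controlled by the new C4 methyl, the planar enolate being alkylated on the face away from it (3S), and since this 3,4-trans isomer is also the more stable one, any equilibration at C3 works in the same direction. The step needs 1,4- over 1,2-regioselectivity, secured by the soft cuprate, and mono- over dimethylation at C3, secured by excess MeI, low temperature and an early quench that keep proton transfer between product and enolate slow. The absolute sense rests only on the configuration of C5, which was fixed in step 2 by the choice of (+)-menthol.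

**Step 4**
Reactants: 8 (3S,4S,5S)-3,4-dimethyl-5-[(1S,2R,5S)-menthyloxy]dihydrofuran-2(3H)-one
Product: 9 (2S,3S)-2,3-dimethylbutane-1,4-diol
Conditions: LiAlH4, THF, 0 °C → reflux; H2O/aq NaOH work-up; menthol removed by hexane/water partition
Reagents that add atoms: none
Why: Exhaustive hydride reduction of the pseudo-ester takes both oxidised carbons (lactone C2 and, after loss of menthoxide on ring opening, acetal C5) down to CH2OH faster than enolisation can occur, so C3 and C4 pass unchanged into the C2-symmetric diol and the auxiliary is recovered.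

**Step 5**
Reactants: 9 (2S,3S)-2,3-dimethylbutane-1,4-diol
Product: 10 (2S,3S)-4-[(tert-butyldimethylsilyl)oxy]-2,3-dimethylbutan-1-ol
Conditions: NaH (1 equiv), THF, rt; then TBSCl (1 equiv), rt
Reagents that add atoms: tert-butyldimethylsilyl chloride, CC(C)(C)[Si](C)(C)Cl
Why: Monosilylation through the sparingly soluble monosodium alkoxide needs no regiocontrol because the two hydroxyls are homotopic (even a 1,5-silyl shift is degenerate), and the cap is required because a free 4-hydroxy sulfonate would undergo 5-exo-tet closure to a tetrahydrofuran on contact with base or a Grignard reagent.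

**Step 6**
Reactants: 10 (2S,3S)-4-[(tert-butyldimethylsilyl)oxy]-2,3-dimethylbutan-1-ol
Product: 11 (2S,3S)-4-[(tert-butyldimethylsilyl)oxy]-2,3-dimethylbutyl 4-methylbenzenesulfonate
Conditions: TsCl, Et3N, DMAP (cat.), CH2Cl2, 0 °C → rt
Reagents that add atoms: 4-methylbenzenesulfonyl chloride, Cc1ccc(cc1)S(=O)(=O)Cl
Why: DMAP-catalysed sulfonylation of a primary alcohol takes place at oxygen only, so no stereocentre is touched.

**Step 7**
Reactants: 12 4-bromo-2-methoxyphenol
Product: 13 (4-bromo-2-methoxyphenoxy)triisopropylsilane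
Conditions: TIPSCl, imidazole, DMF, rt
Reagents that add atoms: triisopropylsilyl chloride, CC(C)[Si](Cl)(C(C)C)C(C)C
Why: In this imidazole-promoted phenol silylation TIPS is chosen because it tolerates Mg, Grignard reagents and mild acid methanolysis and leaves at the end with fluoride, which avoids the hydrogenolysis or strong acid that would endanger the benzylic acetate.

**Step 8**
Reactants: 13 (4-bromo-2-methoxyphenoxy)triisopropylsilane; 11 (2S,3S)-4-[(tert-butyldimethylsilyl)oxy]-2,3-dimethylbutyl 4-methylbenzenesulfonate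
Product: 15 tert-butyldimethylsilyl ether of (2S,3R)-4-[3-methoxy-4-(triisopropylsilyloxy)phenyl]-2,3-dimethylbutan-1-ol, via arylmagnesium bromide 14 (not isolated)
Conditions: Mg, THF, reflux; then 11, Li2CuCl4 (5 mol %), THF, −20 °C → rt
Reagents that add atoms: none
Why: In this Kochi-type copper-catalysed sp2–sp3 coupling the aryl cuprate formed from 14 displaces the primary tosylate in an SN2 manner at CH2 (C7'), so the adjacent stereocentre is unaffected (its descriptor changes to R through priorities only).

**Step 9**
Reactants: 15 tert-butyldimethylsilyl ether of (2S,3R)-4-[3-methoxy-4-(triisopropylsilyloxy)phenyl]-2,3-dimethylbutan-1-ol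
Product: 16 (2S,3R)-4-[3-methoxy-4-(triisopropylsilyloxy)phenyl]-2,3-dimethylbutan-1-ol
Conditions: CSA (10 mol %), MeOH/CH2Cl2, 0 °C
Reagents that add atoms: none
Why: Acid-catalysed methanolysis cleaves a primary alkyl TBS ether far faster than a hindered, poorly basic aryl TIPS ether, so only the alcohol is released.

**Step 10**
Reactants: 16 (2S,3R)-4-[3-methoxy-4-(triisopropylsilyloxy)phenyl]-2,3-dimethylbutan-1-ol
Product: 17 (2S,3R)-4-[3-methoxy-4-(triisopropylsilyloxy)phenyl]-2,3-dimethylbutanal
Conditions: Dess–Martin periodinane, CH2Cl2, 0 °C → rt; used crude at once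
Reagents that add atoms: none
Why: Dess–Martin oxidation stops at the aldehyde and runs without base, so the epimerisable α-centre C8 should be preserved if 17 is used directly.

**Step 11**
Reactants: 18 4-bromo-1,2-dimethoxybenzene; 17 (2S,3R)-4-[3-methoxy-4-(triisopropylsilyloxy)phenyl]-2,3-dimethylbutanal
Product: 20 (1R,2S,3R)-1-(3,4-dimethoxyphenyl)-4-[3-methoxy-4-(triisopropylsilyloxy)phenyl]-2,3-dimethylbutan-1-ol, via veratrylmagnesium bromide 19 (not isolated)
Conditions: Mg, THF, 40 °C; then 17, THF, −78 °C; aq NH4Cl; chromatographic removal of the C1 epimer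
Reagents that add atoms: none
Why: In this Grignard 1,2-addition under Felkin–Anh control the sec-alkyl branch (C8') stands perpendicular to C=O as the large group and the C9 methyl lies on the oxygen side, so the aryl group attacks anti to C8' past the α-hydrogen and should favour the 7,8-syn alcohol, which is 7R for 8S.

**Step 12**
Reactants: 20 (1R,2S,3R)-1-(3,4-dimethoxyphenyl)-4-[3-methoxy-4-(triisopropylsilyloxy)phenyl]-2,3-dimethylbutan-1-ol
Product: 21 (1R,2S,3R)-1-(3,4-dimethoxyphenyl)-4-[3-methoxy-4-(triisopropylsilyloxy)phenyl]-2,3-dimethylbutyl acetate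
Conditions: Ac2O, pyridine, DMAP (cat.), CH2Cl2, 0 °C → rt
Reagents that add atoms: acetic anhydride, CC(=O)OC(C)=O
Why: DMAP-catalysed O-acylation leaves the C7–O bond intact (retention), and the basic medium avoids ionisation of the electron-rich benzylic alcohol.

**Step 13**
Reactants: 21 (1R,2S,3R)-1-(3,4-dimethoxyphenyl)-4-[3-methoxy-4-(triisopropylsilyloxy)phenyl]-2,3-dimethylbutyl acetate
Product: 22 (1R,2S,3R)-1-(3,4-dimethoxyphenyl)-4-(4-hydroxy-3-methoxyphenyl)-2,3-dimethylbutyl acetate (target)
Conditions: TBAF/AcOH (equimolar), THF, 0 °C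
Reagents that add atoms: none
Why: Fluoride-induced desilylation of an aryl silyl ether is fast because phenoxide is a good leaving group, the AcOH buffer keeps the medium too weakly basic to cleave the acetate, and the acetate sits on the benzylic carbon of ring B, which carries no free phenol, so no quinone methide elimination is open.

**Compound list**
1 | furfural | O=Cc1ccco1 | starting material
2 | 2,3,7-trioxabicyclo[2.2.1]hept-5-ene-1-carbaldehyde (furfural endoperoxide, racemic) | O=CC12OOC(C=C1)O2 | intermediate
3 | 5-hydroxyfuran-2(5H)-one (racemic) | O=C1OC(O)C=C1 | intermediate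
4 | (1S,2R,5S)-(+)-menthol | CC(C)[C@H]1CC[C@H](C)C[C@@H]1O | starting material
5 | (5R)-5-[(1S,2R,5S)-menthyloxy]furan-2(5H)-one | O=C1O[C@@H](O[C@H]2C[C@@H](C)CC[C@@H]2C(C)C)C=C1 | intermediate
6 | (5S)-5-[(1S,2R,5S)-menthyloxy]furan-2(5H)-one | O=C1O[C@H](O[C@H]2C[C@@H](C)CC[C@@H]2C(C)C)C=C1 | intermediate
7 | lithium (4S,5S)-4-methyl-5-[(1S,2R,5S)-menthyloxy]-4,5-dihydrofuran-2-olate | [Li+].[O-]C1=C[C@H](C)[C@@H](O[C@H]2C[C@@H](C)CC[C@@H]2C(C)C)O1 | intermediate
8 | (3S,4S,5S)-3,4-dimethyl-5-[(1S,2R,5S)-menthyloxy]dihydrofuran-2(3H)-one | O=C1O[C@H](O[C@H]2C[C@@H](C)CC[C@@H]2C(C)C)[C@@H](C)[C@@H]1C | intermediate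
9 | (2S,3S)-2,3-dimethylbutane-1,4-diol | OC[C@@H](C)[C@H](C)CO | intermediate
10 | (2S,3S)-4-[(tert-butyldimethylsilyl)oxy]-2,3-dimethylbutan-1-ol | OC[C@@H](C)[C@H](C)CO[Si](C)(C)C(C)(C)C | intermediate
11 | (2S,3S)-4-[(tert-butyldimethylsilyl)oxy]-2,3-dimethylbutyl 4-methylbenzenesulfonate | Cc1ccc(cc1)S(=O)(=O)OC[C@@H](C)[C@H](C)CO[Si](C)(C)C(C)(C)C | intermediate
12 | 4-bromo-2-methoxyphenol | COc1cc(Br)ccc1O | starting material
13 | (4-bromo-2-methoxyphenoxy)triisopropylsilane | COc1cc(Br)ccc1O[Si](C(C)C)(C(C)C)C(C)C | intermediate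
14 | [3-methoxy-4-(triisopropylsilyloxy)phenyl]magnesium bromide | COc1cc([Mg]Br)ccc1O[Si](C(C)C)(C(C)C)C(C)C | intermediate
15 | tert-butyldimethylsilyl ether of (2S,3R)-4-[3-methoxy-4-(triisopropylsilyloxy)phenyl]-2,3-dimethylbutan-1-ol | COc1cc(C[C@@H](C)[C@H](C)CO[Si](C)(C)C(C)(C)C)ccc1O[Si](C(C)C)(C(C)C)C(C)C | intermediate
16 | (2S,3R)-4-[3-methoxy-4-(triisopropylsilyloxy)phenyl]-2,3-dimethylbutan-1-ol | COc1cc(C[C@@H](C)[C@H](C)CO)ccc1O[Si](C(C)C)(C(C)C)C(C)C | intermediate
17 | (2S,3R)-4-[3-methoxy-4-(triisopropylsilyloxy)phenyl]-2,3-dimethylbutanal | COc1cc(C[C@@H](C)[C@H](C)C=O)ccc1O[Si](C(C)C)(C(C)C)C(C)C | intermediate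
18 | 4-bromo-1,2-dimethoxybenzene | COc1ccc(Br)cc1OC | starting material
19 | (3,4-dimethoxyphenyl)magnesium bromide | COc1ccc([Mg]Br)cc1OC | intermediate
20 | (1R,2S,3R)-1-(3,4-dimethoxyphenyl)-4-[3-methoxy-4-(triisopropylsilyloxy)phenyl]-2,3-dimethylbutan-1-ol | COc1cc(C[C@@H](C)[C@H](C)[C@@H](O)c2ccc(OC)c(OC)c2)ccc1O[Si](C(C)C)(C(C)C)C(C)C | intermediate
21 | (1R,2S,3R)-1-(3,4-dimethoxyphenyl)-4-[3-methoxy-4-(triisopropylsilyloxy)phenyl]-2,3-dimethylbutyl acetate | COc1cc(C[C@@H](C)[C@H](C)[C@@H](OC(C)=O)c2ccc(OC)c(OC)c2)ccc1O[Si](C(C)C)(C(C)C)C(C)C | intermediate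
22 | (1R,2S,3R)-1-(3,4-dimethoxyphenyl)-4-(4-hydroxy-3-methoxyphenyl)-2,3-dimethylbutyl acetate | COc1cc(C[C@@H](C)[C@H](C)[C@@H](OC(C)=O)c2ccc(OC)c(OC)c2)ccc1O | target

**Totals**
Total step count: 13.
Longest linear sequence: 12 steps (steps 1–6 and 8–13, from furfural). Step 7 is a one-step side branch for ring A.

**Three steps most likely to fail**

1. **Step 11.** Facial selectivity may be poor. The size difference between the C9 methyl and the sec-alkyl branch is modest, so the aryl group may attack both aldehyde faces, and some enolisation of the aldehyde may erode C8.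
 - The fallback sets out from 20, taken as the crude mixture with its C1 epimer, and replaces C–C bond-forming stereocontrol by a redox/inversion sequence.
 - Dess–Martin oxidation should give the aryl ketone (2S,3R)-1-(3,4-dimethoxyphenyl)-4-[3-methoxy-4-(triisopropylsilyloxy)phenyl]-2,3-dimethylbutan-1-one F1.
 - In this ketone the bulky aryl group locks the Felkin–Anh conformer, so LiBH(s-Bu)3 in THF at −78 °C should deliver hydride anti to C8' and give the 7,8-anti alcohol (1S,2S,3R)-1-(3,4-dimethoxyphenyl)-4-[3-methoxy-4-(triisopropylsilyloxy)phenyl]-2,3-dimethylbutan-1-ol F2.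
 - A Mitsunobu reaction with AcOH (PPh3, DIAD, toluene, 0 °C, kept cold to hold the SN2 course) inverts C7 and installs the acetate in the same operation. The fallback comes back to the route at 21.

2. **Step 3.** Alkylation of the copper-containing enolate may be sluggish or unselective. Proton transfer could return unmethylated lactone or lead to double methylation at C3, and excess cuprate competes for MeI.
 - The fallback sets out from 6 and delivers the C4 methyl as a sulfur-stabilised carbanion instead of a cuprate.
 - Tris(phenylthio)methyllithium F3 (from tris(phenylthio)methane and n-BuLi, THF, −78 °C) should add 1,4 anti to the menthyloxy group.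
 - This gives the copper-free lithium (4S,5S)-5-[(1S,2R,5S)-menthyloxy]-4-[tris(phenylthio)methyl]-4,5-dihydrofuran-2-olate F4.
 - F4 is methylated in the same flask with MeI, anti to the very large C4 group, to give (3S,4S,5S)-3-methyl-5-[(1S,2R,5S)-menthyloxy]-4-[tris(phenylthio)methyl]dihydrofuran-2(3H)-one F5.
 - Raney Ni in EtOH then cleaves the three C–S bonds and leaves CH3 on C4. The fallback comes back to the route at 8.

3. **Step 8.** Substitution at the β-branched primary carbon may be slow, which would let biaryl homocoupling and attack of the Grignard reagent at sulfur take over.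
 - The fallback sets out from 10 and reverses the polarity, so that the chain becomes the nucleophile and ring A the electrophile.
 - I2, PPh3 and imidazole in CH2Cl2 should give tert-butyl{[(2S,3S)-4-iodo-2,3-dimethylbutyl]oxy}dimethylsilane F6.
 - Zinc insertion (Zn dust, LiCl, THF) should give {(2S,3S)-4-[(tert-butyldimethylsilyl)oxy]-2,3-dimethylbutyl}zinc iodide F7.
 - A Negishi coupling of F7 with aryl bromide 13 (Pd(OAc)2, SPhos, THF, 40 °C) forms the C7'–aryl bond. The fallback comes back to the route at 15.

**Further compounds**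
F1 | step 11 | (2S,3R)-1-(3,4-dimethoxyphenyl)-4-[3-methoxy-4-(triisopropylsilyloxy)phenyl]-2,3-dimethylbutan-1-one | COc1cc(C[C@@H](C)[C@H](C)C(=O)c2ccc(OC)c(OC)c2)ccc1O[Si](C(C)C)(C(C)C)C(C)C
F2 | step 11 | (1S,2S,3R)-1-(3,4-dimethoxyphenyl)-4-[3-methoxy-4-(triisopropylsilyloxy)phenyl]-2,3-dimethylbutan-1-ol | COc1cc(C[C@@H](C)[C@H](C)[C@H](O)c2ccc(OC)c(OC)c2)ccc1O[Si](C(C)C)(C(C)C)C(C)C
F3 | step 3 | tris(phenylthio)methyllithium | [Li]C(Sc1ccccc1)(Sc1ccccc1)Sc1ccccc1
F4 | step 3 | lithium (4S,5S)-5-[(1S,2R,5S)-menthyloxy]-4-[tris(phenylthio)methyl]-4,5-dihydrofuran-2-olate | [Li+].[O-]C1=C[C@H](C(Sc2ccccc2)(Sc3ccccc3)Sc4ccccc4)[C@@H](O[C@H]5C[C@@H](C)CC[C@@H]5C(C)C)O1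
F5 | step 3 | (3S,4S,5S)-3-methyl-5-[(1S,2R,5S)-menthyloxy]-4-[tris(phenylthio)methyl]dihydrofuran-2(3H)-one | O=C1O[C@H](O[C@H]2C[C@@H](C)CC[C@@H]2C(C)C)[C@@H](C(Sc3ccccc3)(Sc4ccccc4)Sc5ccccc5)[C@@H]1C
F6 | step 8 | tert-butyl{[(2S,3S)-4-iodo-2,3-dimethylbutyl]oxy}dimethylsilane | IC[C@@H](C)[C@H](C)CO[Si](C)(C)C(C)(C)C
F7 | step 8 | {(2S,3S)-4-[(tert-butyldimethylsilyl)oxy]-2,3-dimethylbutyl}zinc iodide | I[Zn]C[C@@H](C)[C@H](C)CO[Si](C)(C)C(C)(C)C
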